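Ring A is cut from ring B at C1–C10 and C3–C4, so that C1–C2–C3 arrives as one trimethylene unit and both new bonds end on the carbons that flank C5. The key step is a one-pot [3+3] annulation of an enantiopure ring B enone, (S)-4-(methoxycarbonylmethyl)-3-methylcyclohex-2-enone: copper-catalysed conjugate addition of 3-chloropropylzinc iodide at C10, trans to the C5 arm, then ester-enolate cycloalkylation at C4 closes the trans-decalin. It exploits that C10 is beta to the C8 carbonyl (the later exocyclic methylene carbon) and C4 is alpha to the C19 carboxyl. C4 methylation, C9 alkylation with an (R)-iodide, methylenation and formylation complete the route.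

Key step: step 4

Remark: labdane numbering (C1–C20) is used for all ring compounds; the (R)-CBS catalyst is assumed to give the (S)-alcohol by the usual model, and methyl (R)-3-methylglutarate is taken as a commercial compound.

Step 1
Reactants: 1 2-methylcyclohex-2-en-1-one
Product: 2 (S)-2-methylcyclohex-2-en-1-ol
Conditions: (R)-2-methyl-CBS-oxazaborolidine (10 mol %), BH3·SMe2, THF, −20 °C
Reagents that add atoms: none
Why: Corey–Bakshi–Shibata reduction, in which the oxazaborolidine–borane complex delivers hydride to one carbonyl face (alkenyl side as the large group), should set the C9 carbinol as (S).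

Step 2
Reactants: 2 (S)-2-methylcyclohex-2-en-1-ol; 3 trimethyl orthoacetate
Product: 5 methyl 2-[(1S)-2-methylcyclohex-2-en-1-yl]acetate, via mixed ketene acetal 4 (not isolated)
Conditions: 3 (excess), EtCO2H (cat.), 140 °C, MeOH distilled off
Reagents that add atoms: none
Why: Johnson–Claisen rearrangement, in which ketene acetal 4 rearranges suprafacially, so the C9–O configuration is transferred to C5 as the C4–C5 bond forms on the same ring face and the alkene moves to C9=C10.

Step 3
Reactants: 5 methyl 2-[(1S)-2-methylcyclohex-2-en-1-yl]acetate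
Product: 6 methyl 2-[(1S)-2-methyl-4-oxocyclohex-2-en-1-yl]acetate
Conditions: Rh2(C6H10NO)4 (dirhodium tetracaprolactamate, 1 mol %), t-BuOOH (aq.), K2CO3, CH2Cl2, rt
Reagents that add atoms: tert-butyl hydroperoxide, CC(C)(C)OO
Why: Allylic C–H oxidation by tert-butylperoxyl radicals should attack the unhindered ring methylene C8 next to the alkene CH and give the conjugated enone, as trisubstituted cyclohexenes give 3-substituted cyclohexenones, with C5 untouched.

Step 4
Reactants: 6 methyl 2-[(1S)-2-methyl-4-oxocyclohex-2-en-1-yl]acetate; 7 1-chloro-3-iodopropane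
Product: 11 methyl 4a-methyl-6-(trimethylsilyloxy)-1,2,3,4,4a,7,8,8a-octahydronaphthalene-1-carboxylate (trans-fused; 5α-H; 10β-Me; ester 4α), via 3-chloropropylzinc iodide 8 (not isolated), via chloropropyl silyl enol ether 9 (not isolated), via ester lithium enolate 10 (not isolated)
Conditions: 7, Zn dust, THF, 40 °C; then 6, CuBr·SMe2 (10 mol %), Me3SiCl, HMPA, THF, −78 → 0 °C; hexane, filtration, evaporation; then LiN(iPr)2, THF–HMPA, −78 °C → rt
Reagents that add atoms: chlorotrimethylsilane, C[Si](C)(C)Cl
Why: Zinc inserts into the C–I bond of 7, and alkylzinc 8, transmetalated to copper and assisted by Me3SiCl, adds 1,4 to the enone so that C1 bonds to C10 and the C8–C9 enolate is trapped as silyl enol ether 9; LiN(iPr)2 then deprotonates only the ester arm, and enolate 10 displaces chloride at C3 to form C3–C4. The closest known reaction type is the conjugate addition–cycloalkylation annulation with a bifunctional organometallic (nucleophile plus latent electrophile), here as a [3+3] variant that ends on the ester carbon instead of the ketone alpha carbon. Ring A closes by a 6-exo-tet SN2 alkylation through a chair transition state. C10 is controlled by C5: allylic strain with the C10 methyl holds the C5 arm pseudoaxial, so the reagent attacks axially on the opposite face, which places the new chain trans to the arm and, after closure, should give the trans ring fusion with the C10 methyl beta and H5 alpha; C4 is expected to form with the ester equatorial through the hydrogen-eclipsed enolate conformer, and this centre is reset in step 5. The step needs 1,4- over 1,2-addition (copper and Me3SiCl), reaction at the C–Zn end without loss of the C–Cl end (zinc inserts only into C–I), and closure at C4 and not at C9, which is secured because the ketone enolate is masked as the silyl enol ether.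

Step 5
Reactants: 11 bicyclic silyl enol ether (C4–H ester)
Product: 13 methyl 1,4a-dimethyl-6-(trimethylsilyloxy)-1,2,3,4,4a,7,8,8a-octahydronaphthalene-1-carboxylate (4β-CO2Me axial; 4α-Me; 5α-H; 10β-Me), via ester lithium enolate 12 (not isolated)
Conditions: LiN(iPr)2, THF, −78 °C; MeI, −78 → 0 °C
Reagents that add atoms: iodomethane, CI
Why: Ester enolate alkylation, in which iodomethane approaches the exocyclic enolate from the equatorial alpha face because the beta face is shielded by the axial C10 methyl, should set C4 with the ester axial (C19) and the new methyl equatorial.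

Step 6
Reactants: 14 methyl (R)-3-methylglutarate
Product: 15 methyl (R)-5-hydroxy-3-methylpentanoate
Conditions: BH3·SMe2, THF, 0 °C → rt
Reagents that add atoms: none
Why: Borane reduction is chemoselective for the carboxylic acid over the methyl ester and leaves the stereocentre (future C13) untouched.

Step 7
Reactants: 15 methyl (R)-5-hydroxy-3-methylpentanoate
Product: 16 methyl (R)-5-(tert-butyldimethylsilyloxy)-3-methylpentanoate
Conditions: t-BuMe2SiCl, imidazole, DMF, rt
Reagents that add atoms: tert-butyldimethylsilyl chloride, CC(C)(C)[Si](C)(C)Cl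
Why: Silylation of the primary alcohol prevents lactonisation and protects the future C15 oxygen.

Step 8
Reactants: 16 methyl (R)-5-(tert-butyldimethylsilyloxy)-3-methylpentanoate
Product: 17 (S)-5-(tert-butyldimethylsilyloxy)-3-methylpentan-1-ol
Conditions: LiAlH4, Et2O, 0 °C
Reagents that add atoms: none
Why: Hydride reduction of the methyl ester gives the primary alcohol while the silyl ether survives (the descriptor changes only through the priority rules).

Step 9
Reactants: 17 (S)-5-(tert-butyldimethylsilyloxy)-3-methylpentan-1-ol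
Product: 18 (R)-tert-butyl[(5-iodo-3-methylpentyl)oxy]dimethylsilane
Conditions: PPh3, I2, imidazole, CH2Cl2, 0 °C → rt
Reagents that add atoms: iodine, II
Why: Appel-type iodination replaces the primary hydroxyl by SN2 at CH2, remote from the stereocentre.

Step 10
Reactants: 13 methylated bicyclic silyl enol ether; 18 (R)-tert-butyl[(5-iodo-3-methylpentyl)oxy]dimethylsilane
Product: 20 methyl (13S)-15-(tert-butyldimethylsilyloxy)-8-oxo-17-norlabdan-19-oate (5α-H; 9α-H; 10β-Me), via lithium enolate 19 (not isolated)
Conditions: MeLi, THF, 0 °C → rt; HMPA, 18, −30 °C → rt; then NaOMe (cat.), MeOH, rt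
Reagents that add atoms: none
Why: Regiospecific enolate alkylation, in which MeLi cleaves the O–Si bond to give the C8–C9 lithium enolate (the hindered axial ester is spared) and the primary iodide alkylates C9; axial attack may first give the axial epimer, and NaOMe equilibration through the enolate should leave the side chain equatorial (beta) with H9 alpha.

Step 11
Reactants: 20 methyl (13S)-15-(tert-butyldimethylsilyloxy)-8-oxo-17-norlabdan-19-oate
Product: 21 methyl (13S)-15-(tert-butyldimethylsilyloxy)labd-8(17)-en-19-oate
Conditions: Ph3PCH3Br, KOtBu, toluene, 90 °C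
Reagents that add atoms: methyltriphenylphosphonium bromide, C[P+](c1ccccc1)(c1ccccc1)c1ccccc1.[Br-]
Why: Wittig methylenation of the hindered C8 ketone installs the exocyclic alkene; the basic medium keeps C9 at its thermodynamic (desired) configuration and the hindered ester is inert.

Step 12
Reactants: 21 methyl (13S)-15-(tert-butyldimethylsilyloxy)labd-8(17)-en-19-oate
Product: 22 methyl (13S)-15-hydroxylabd-8(17)-en-19-oate
Conditions: Bu4NF, THF, rt
Reagents that add atoms: none
Why: Fluoride-mediated desilylation frees the primary alcohol without touching the alkene or the ester.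

Step 13
Reactants: 22 methyl (13S)-15-hydroxylabd-8(17)-en-19-oate
Product: 23 (13S)-15-hydroxylabd-8(17)-en-19-oic acid
Conditions: NaSEt, DMF, 100 °C; aq. HCl work-up
Reagents that add atoms: none
Why: Nucleophilic O-demethylation, in which thiolate attacks the ester methyl group by SN2, cleaves the axial C19 ester without attack at its hindered carbonyl and leaves the exocyclic alkene in place.

Step 14
Reactants: 23 (13S)-15-hydroxylabd-8(17)-en-19-oic acid
Product: 24 (13S)-15-formyloxylabd-8(17)-en-19-oic acid
Conditions: HCO2CH2CF3 (excess), THF, 65 °C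
Reagents that add atoms: 2,2,2-trifluoroethyl formate, O=COCC(F)(F)F
Why: Acyl transfer from the activated formate should formylate the primary alcohol chemoselectively under neutral conditions, leaving the hindered carboxylic acid and the exocyclic alkene unchanged.

Compound list
1 | 2-methylcyclohex-2-en-1-one | CC1=CCCCC1=O | starting material
2 | (S)-2-methylcyclohex-2-en-1-ol | O[C@H]1CCCC=C1C | intermediate
3 | trimethyl orthoacetate | CC(OC)(OC)OC | starting material
4 | mixed ketene acetal, 1-methoxy-1-[(S)-2-methylcyclohex-2-enyloxy]ethene | C=C(OC)O[C@H]1CCCC=C1C | intermediate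
5 | methyl 2-[(1S)-2-methylcyclohex-2-en-1-yl]acetate | COC(=O)C[C@@H]1CCCC=C1C | intermediate
6 | methyl 2-[(1S)-2-methyl-4-oxocyclohex-2-en-1-yl]acetate | COC(=O)C[C@@H]1CCC(=O)C=C1C | intermediate
7 | 1-chloro-3-iodopropane | ClCCCI | starting material
8 | 3-chloropropylzinc iodide | ClCCC[Zn]I | intermediate
9 | methyl 2-[(1S,2S)-2-(3-chloropropyl)-2-methyl-4-(trimethylsilyloxy)cyclohex-3-en-1-yl]acetate (chloropropyl trans to the acetate arm) | C[Si](C)(C)OC1=C[C@@](C)(CCCCl)[C@H](CC(=O)OC)CC1 | intermediate
10 | ester lithium enolate of 9 | C[Si](C)(C)OC1=C[C@@](C)(CCCCl)[C@H](C=C(OC)O[Li])CC1 | intermediate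
11 | methyl 4a-methyl-6-(trimethylsilyloxy)-1,2,3,4,4a,7,8,8a-octahydronaphthalene-1-carboxylate (trans-fused; 5α-H; 10β-Me; ester 4α) | C[Si](C)(C)OC1=C[C@@]2(C)CCC[C@@H](C(=O)OC)[C@@H]2CC1 | intermediate
12 | ester lithium enolate of 11 | C[Si](C)(C)OC1=C[C@@]2(C)CCCC(=C(OC)O[Li])[C@@H]2CC1 | intermediate
13 | methyl 1,4a-dimethyl-6-(trimethylsilyloxy)-1,2,3,4,4a,7,8,8a-octahydronaphthalene-1-carboxylate (4β-CO2Me axial; 4α-Me; 5α-H; 10β-Me) | C[Si](C)(C)OC1=C[C@@]2(C)CCC[C@](C)(C(=O)OC)[C@@H]2CC1 | intermediate
14 | methyl (R)-3-methylglutarate, (3R)-5-methoxy-3-methyl-5-oxopentanoic acid | OC(=O)C[C@@H](C)CC(=O)OC | starting material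
15 | methyl (R)-5-hydroxy-3-methylpentanoate | OCC[C@@H](C)CC(=O)OC | intermediate
16 | methyl (R)-5-(tert-butyldimethylsilyloxy)-3-methylpentanoate | CC(C)(C)[Si](C)(C)OCC[C@@H](C)CC(=O)OC | intermediate
17 | (S)-5-(tert-butyldimethylsilyloxy)-3-methylpentan-1-ol | CC(C)(C)[Si](C)(C)OCC[C@@H](C)CCO | intermediate
18 | (R)-tert-butyl[(5-iodo-3-methylpentyl)oxy]dimethylsilane | CC(C)(C)[Si](C)(C)OCC[C@@H](C)CCI | intermediate
19 | C8–C9 lithium enolate from 13 | [Li]OC1=C[C@@]2(C)CCC[C@](C)(C(=O)OC)[C@@H]2CC1 | intermediate
20 | methyl (13S)-15-(tert-butyldimethylsilyloxy)-8-oxo-17-norlabdan-19-oate (5α-H; 9α-H; 10β-Me) | O=C1CC[C@@H]2[C@](C)(CCC[C@]2(C)C(=O)OC)[C@H]1CC[C@H](C)CCO[Si](C)(C)C(C)(C)C | intermediate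
21 | methyl (13S)-15-(tert-butyldimethylsilyloxy)labd-8(17)-en-19-oate | C=C1CC[C@@H]2[C@](C)(CCC[C@]2(C)C(=O)OC)[C@H]1CC[C@H](C)CCO[Si](C)(C)C(C)(C)C | intermediate
22 | methyl (13S)-15-hydroxylabd-8(17)-en-19-oate | C=C1CC[C@@H]2[C@](C)(CCC[C@]2(C)C(=O)OC)[C@H]1CC[C@H](C)CCO | intermediate
23 | (13S)-15-hydroxylabd-8(17)-en-19-oic acid | C=C1CC[C@@H]2[C@](C)(CCC[C@]2(C)C(=O)O)[C@H]1CC[C@H](C)CCO | intermediate
24 | (13S)-15-formyloxylabd-8(17)-en-19-oic acid | C=C1CC[C@@H]2[C@](C)(CCC[C@]2(C)C(=O)O)[C@H]1CC[C@H](C)CCOC=O | target

Total step count: 14. Longest linear sequence: 10 steps (steps 1–5 and 10–14, from 1).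

Steps most likely to fail

Step 4. The 1,4-addition may stall at the fully substituted, gamma-branched beta carbon. The zinc reagent may be lost by 1,3-elimination to cyclopropane, or the silyl enol ether may be lost before the enolate closes ring A. The fallback sets out from 6 and comes back at 11, forming the two bonds in separate operations. Allylcopper (from allylmagnesium chloride and CuI·2LiCl) with Me3SiCl in THF at −78 °C adds 1,4 to 6, trans to the arm, to give the allyl silyl enol ether F1. Hydrozirconation of the terminal alkene with Cp2Zr(H)Cl followed by iodine gives the primary iodide F2. LiN(iPr)2 in THF–HMPA then closes C3–C4 and gives 11.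

Step 10. C-alkylation of the hindered enolate next to the quaternary C10 by an unactivated iodide may be slow, so that proton transfer leads to alkylation at C7, or O-alkylation intervenes. The fallback sets out from 13 (and alcohol 17) and comes back at 20. Alcohol 17 is oxidised (TEMPO, PhI(OAc)2) to (R)-5-(tert-butyldimethylsilyloxy)-3-methylpentanal F3. Mukaiyama aldol addition of 13 to F3 (TiCl4, CH2Cl2, −78 °C) gives the beta-hydroxy ketone F4. Dehydration (MsCl, Et3N, then DBU) gives the C9=C11 enone F5. Hydrogenation of this conjugated alkene (H2, Pd/C, EtOAc) and NaOMe equilibration of C9 give 20.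

Step 3. Hydrogen abstraction may occur at C5 or at the C10 methyl instead of C8, giving regioisomeric oxidation. The fallback sets out from 5 and comes back at 6. Epoxidation with mCPBA gives the C9–C10 epoxide F6. Opening at the less substituted C9 by PhSeNa (from (PhSe)2 and NaBH4, EtOH) gives the hydroxy selenide F7. Oxidation with H2O2 and selenoxide syn-elimination toward C8 give the tertiary allylic alcohol F8. Oxidative 1,3-transposition with pyridinium chlorochromate (CH2Cl2, rt) gives 6.

Further compounds
F1 | step 4 | methyl 2-[(1S,2S)-2-allyl-2-methyl-4-(trimethylsilyloxy)cyclohex-3-en-1-yl]acetate | C[Si](C)(C)OC1=C[C@@](C)(CC=C)[C@H](CC(=O)OC)CC1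
F2 | step 4 | methyl 2-[(1S,2S)-2-(3-iodopropyl)-2-methyl-4-(trimethylsilyloxy)cyclohex-3-en-1-yl]acetate | C[Si](C)(C)OC1=C[C@@](C)(CCCI)[C@H](CC(=O)OC)CC1
F3 | step 10 | (R)-5-(tert-butyldimethylsilyloxy)-3-methylpentanal | CC(C)(C)[Si](C)(C)OCC[C@@H](C)CC=O
F4 | step 10 | methyl (13R)-15-(tert-butyldimethylsilyloxy)-11-hydroxy-8-oxo-17-norlabdan-19-oate (mixture at C9 and C11) | O=C1CC[C@@H]2[C@](C)(CCC[C@]2(C)C(=O)OC)C1C(O)C[C@H](C)CCO[Si](C)(C)C(C)(C)C
F5 | step 10 | methyl (13S)-15-(tert-butyldimethylsilyloxy)-8-oxo-17-norlabd-9(11)-en-19-oate (alkene isomers) | O=C1CC[C@@H]2[C@](C)(CCC[C@]2(C)C(=O)OC)C1=CC[C@H](C)CCO[Si](C)(C)C(C)(C)C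
F6 | step 3 | methyl 2-[(1S)-2,3-epoxy-2-methylcyclohexyl]acetate | COC(=O)C[C@@H]1CCCC2OC12C
F7 | step 3 | methyl 2-[(1S)-2-hydroxy-2-methyl-3-(phenylselanyl)cyclohexyl]acetate | COC(=O)C[C@@H]1CCCC([Se]c2ccccc2)C1(C)O
F8 | step 3 | methyl 2-[(1S)-2-hydroxy-2-methylcyclohex-3-en-1-yl]acetate | COC(=O)C[C@@H]1CCC=CC1(C)O
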